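**Plan** (elemane locants: cyclohexane C5–C10, C10 quaternary with CH3 and the vinyl group C1=C2; lactone O–C6, C7, C11(=C13), C12; ester oxygen on C8; acrylic acid C4(=C3)–C15 on C5)
Retrosynthesis cuts: C15 acid back to an isopropenyl CH3; the C8–O tigloyl ester; then, in one event, the C8–C9 ring bond and the C10–CH3 bond; then C7–C8 and C11–C13; C6–C7; C5–C10.
Enabling feature: C10 is allylic (its vinyl group) and 1,3 to C8 across the C9 methylene, and the C8 oxygen and the C10 methyl are cis-diaxial on the cyclohexane. A C8 aldehyde can therefore close onto a 2-substituted buta-1,3-diene (C9=C10–C1=C2), and the oxygen-bound aluminate can deliver CH3 to C10.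
Forward order: allenylmethyl ester → dienyl acid (C5–C10) → butenolide (ring 1) → trans lactone aldehyde → cyclohexane (ring 2) → tiglate, methylene lactone, acid.
Stereochemistry: C5 from a reagent-controlled Ireland–Claisen rearrangement, C6 from a catalyst-controlled alkynylation, C7 from anti conjugate addition to the butenolide, C8 and C10 from the chair of the key step.

Key step: step 9

Assumption: in steps 2 and 5 the named enantiomer of the chiral controller is taken to give the configuration drawn; the antipode is equally available and would be used if the sense of induction is the reverse.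

Step 1
Reactants: 1 buta-2,3-dien-1-ol; 2 3-methylbut-3-enoic acid
Product: 3 buta-2,3-dien-1-yl 3-methylbut-3-enoate
Conditions: DCC, DMAP (5 mol %), CH2Cl2, 0 °C
Reagents that add atoms: none
Why: Steglich esterification at 0 °C should join acid and allenic alcohol without moving the β,γ-double bond into conjugation; no stereocentre is formed.

Step 2
Reactants: 3 buta-2,3-dien-1-yl 3-methylbut-3-enoate
Product: 6 (2S)-3-methylidene-2-(prop-1-en-2-yl)pent-4-enoic acid, via boron ketene acetal 4 (not isolated), via acyloxyborane 5 (not isolated)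
Conditions: (R,R)-2-bromo-1,3-bis[[3,5-bis(trifluoromethyl)phenyl]sulfonyl]-4,5-diphenyl-1,3,2-diazaborolidine (1.1 equiv), Et3N, toluene/hexane, −78 °C then −20 °C; aqueous work-up
Reagents that add atoms: none
Why: Enantioselective Ireland–Claisen rearrangement through the boron ketene acetal, in which the ester α-carbon (C5) bonds to the central allene carbon (C10) in a chair [3,3] transition state, turning the allenylmethyl group into the 2-substituted buta-1,3-diene, while the C2-symmetric bis-sulfonamide on boron and the E(O)-enolate geometry should fix the enolate face and set C5 as S.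

Step 3
Reactants: 6 (2S)-3-methylidene-2-(prop-1-en-2-yl)pent-4-enoic acid
Product: 7 (2S)-3-methylidene-2-(prop-1-en-2-yl)pent-4-en-1-ol
Conditions: LiAlH4, Et2O, 0 °C; H2O, NaOH (aq)
Reagents that add atoms: none
Why: Hydride reduction of the carboxylic acid with LiAlH4 should leave the isolated alkene and the unactivated diene untouched, and C5 is protected from epimerisation because the substrate reacts as its carboxylate.

Step 4
Reactants: 7 (2S)-3-methylidene-2-(prop-1-en-2-yl)pent-4-en-1-ol
Product: 8 (2S)-3-methylidene-2-(prop-1-en-2-yl)pent-4-enal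
Conditions: Dess–Martin periodinane, NaHCO3, CH2Cl2, 0 °C; used at once
Reagents that add atoms: none
Why: Dess–Martin oxidation under bicarbonate buffer gives the aldehyde without base or heat, which matters because C5 is doubly allylic and α to the formyl group.

Step 5
Reactants: 8 (2S)-3-methylidene-2-(prop-1-en-2-yl)pent-4-enal; 9 methyl prop-2-ynoate
Product: 10 methyl (4R,5S)-4-hydroxy-6-methylidene-5-(prop-1-en-2-yl)oct-7-en-2-ynoate
Conditions: Me2Zn (3 equiv), (S,S)-ProPhenol (20 mol %), toluene, 0 °C; NH4Cl (aq)
Reagents that add atoms: none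
Why: Catalytic enantioselective alkynylation of an aldehyde by the alkynylzinc reagent formed from 9 and Me2Zn; the two alkenyl groups on C5 are nearly equal in size, so the aldehyde has little facial bias of its own and the catalyst should set C6 as R.

Step 6
Reactants: 10 methyl (4R,5S)-4-hydroxy-6-methylidene-5-(prop-1-en-2-yl)oct-7-en-2-ynoate
Product: 12 (5S)-5-[(3S)-2-methyl-4-methylidenehexa-1,5-dien-3-yl]furan-2(5H)-one, via cis-hydroxy enoate 11 (not isolated)
Conditions: H2 (1 atm), Pd/CaCO3 poisoned with Pb(OAc)2, quinoline, EtOAc, 20 °C; then PPTS (cat.)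
Reagents that add atoms: none
Why: Lindlar semihydrogenation of the ynoate gives the cis-enoate, which lactonises with loss of methanol to the butenolide; the alkyne binds to poisoned palladium far more strongly than the diene or the isopropenyl group, and no stereocentre is touched.

Step 7
Reactants: 12 (5S)-5-[(3S)-2-methyl-4-methylidenehexa-1,5-dien-3-yl]furan-2(5H)-one; 13 bis(phenylsulfanyl)methane
Product: 16 [(3R,4S,5R)-4-[bis(phenylsulfanyl)methyl]-5-[(3S)-2-methyl-4-methylidenehexa-1,5-dien-3-yl]-2-oxooxolan-3-yl]methyl acetate, via lithium enolate 14 (not isolated), via lithium alkoxide 15 (not isolated)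
Conditions: 13, n-BuLi, THF, −78 °C; then 12; CH2O (gas), −78 to −40 °C; Ac2O, −40 to 0 °C
Reagents that add atoms: formaldehyde C=O; acetic anhydride CC(=O)OC(C)=O
Why: Tandem conjugate addition–aldol reaction in which the sulfur-stabilised formyl anion equivalent adds to the butenolide anti to the C6 side chain (C7 trans to C6), the lactone enolate is hydroxymethylated anti to the new C7 group and the alkoxide is acetylated, which stores the future exocyclic methylene as a β-acetoxy lactone.

Step 8
Reactants: 16 [(3R,4S,5R)-4-[bis(phenylsulfanyl)methyl]-5-[(3S)-2-methyl-4-methylidenehexa-1,5-dien-3-yl]-2-oxooxolan-3-yl]methyl acetate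
Product: 17 [(3R,4S,5R)-4-formyl-5-[(3S)-2-methyl-4-methylidenehexa-1,5-dien-3-yl]-2-oxooxolan-3-yl]methyl acetate
Conditions: PhI(OCOCF3)2, NaHCO3, MeCN/H2O (9:1), 0 °C
Reagents that add atoms: water O
Why: Oxidative dithioacetal hydrolysis with a λ3-iodane, which should oxidise sulfur much faster than the alkenes, releases the C8 aldehyde, whose α-centre C7 already has the more stable trans arrangement.

Step 9
Reactants: 17 [(3R,4S,5R)-4-formyl-5-[(3S)-2-methyl-4-methylidenehexa-1,5-dien-3-yl]-2-oxooxolan-3-yl]methyl acetate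
Product: 18 [(3R,3aR,4R,6S,7S,7aR)-6-ethenyl-4-hydroxy-6-methyl-2-oxo-7-(prop-1-en-2-yl)octahydro-1-benzofuran-3-yl]methyl acetate
Conditions: Me3Al (2.5 equiv), CH2Cl2, −78 to −30 °C; 1 M HCl (aq), 0 °C
Reagents that add atoms: trimethylaluminium C[Al](C)C
Why: Proposed new method: Me3Al-mediated methylative Prins cyclisation, in which the AlMe3-complexed C8 aldehyde is attacked by the terminal CH2 (C9) of the 2-substituted buta-1,3-diene to give a zwitterion (allyl cation C10–C1–C2 and oxygen-bound trimethylaluminate) that collapses by transfer of CH3 from aluminium to C10 through a six-membered array on the face that carries the oxygen. The closest known reaction types are the alkylaluminium-promoted Prins additions of aldehydes to alkenes, in which the zwitterion collapses by syn transfer of chloride or methyl from the aluminate, and the type 2 carbonyl-ene cyclisations of aldehydes onto 1,1-disubstituted alkenes that give 3-methylenecyclohexanols. The cyclohexane closes in the 6-endo mode of that type 2 topology (C8 to C9, tether on the internal alkene carbon C10) through a chair in which the C5, C6 and C7 substituents are equatorial. C8 is set by the axial position the aluminate oxygen must take to reach C10 (closure with an equatorial oxygen cannot collapse and should revert), and C10 is set by the internal delivery, which places CH3 axial and cis to the C8 oxygen and leaves the vinyl group equatorial. The step needs closure by the diene and not by the isopropenyl group, ring closure before methyl transfer to the carbonyl carbon, and delivery to C10 and not C2: the C5 configuration allows a chair with an equatorial bystander only when the diene closes, the intramolecular closure should outrun bimolecular carbonyl methylation at −78 °C, and the six-membered delivery favours C10 while closure of oxygen onto C2 would give a bridgehead alkene.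

Step 10
Reactants: 18 [(3R,3aR,4R,6S,7S,7aR)-6-ethenyl-4-hydroxy-6-methyl-2-oxo-7-(prop-1-en-2-yl)octahydro-1-benzofuran-3-yl]methyl acetate; 19 (2E)-2-methylbut-2-enoyl chloride
Product: 21 (3aR,4R,6S,7S,7aR)-6-ethenyl-6-methyl-3-methylidene-2-oxo-7-(prop-1-en-2-yl)octahydro-1-benzofuran-4-yl (2E)-2-methylbut-2-enoate, via acetoxymethyl lactone tiglate 20 (not isolated)
Conditions: 19, Et3N, DMAP, CH2Cl2, 0 to 35 °C; then DBU, 0 °C
Reagents that add atoms: none
Why: DMAP-catalysed acylation of the hindered axial C8 alcohol by the acid chloride, then E1cB elimination of acetic acid from the β-acetoxy lactone with DBU, should unveil the α-methylene lactone; the tiglate keeps its stable E geometry and C11 becomes sp2.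

Step 11
Reactants: 21 (3aR,4R,6S,7S,7aR)-6-ethenyl-6-methyl-3-methylidene-2-oxo-7-(prop-1-en-2-yl)octahydro-1-benzofuran-4-yl (2E)-2-methylbut-2-enoate
Product: 23 (3aR,4R,6S,7R,7aR)-6-ethenyl-6-methyl-3-methylidene-2-oxo-7-(3-oxoprop-1-en-2-yl)octahydro-1-benzofuran-4-yl (2E)-2-methylbut-2-enoate, via allylic alcohol 22 (not isolated)
Conditions: SeO2 (0.3 equiv), t-BuOOH, CH2Cl2, 20 °C; then MnO2, CH2Cl2, 20 °C
Reagents that add atoms: tert-butyl hydroperoxide CC(C)(C)OO
Why: Riley allylic oxidation (ene reaction then [2,3]-shift) at the CH3 of the isopropenyl group, the only electron-rich alkene with allylic hydrogen on a methyl group (the vinyl group has none, the methylene lactone and the tiglate are electron-poor), followed by MnO2 oxidation of the allylic alcohol to the 2-substituted acrolein.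

Step 12
Reactants: 23 (3aR,4R,6S,7R,7aR)-6-ethenyl-6-methyl-3-methylidene-2-oxo-7-(3-oxoprop-1-en-2-yl)octahydro-1-benzofuran-4-yl (2E)-2-methylbut-2-enoate
Product: 24 2-[(3aR,4R,6S,7R,7aR)-6-ethenyl-6-methyl-3-methylidene-4-{[(2E)-2-methylbut-2-enoyl]oxy}-2-oxooctahydro-1-benzofuran-7-yl]prop-2-enoic acid
Conditions: NaClO2, NaH2PO4, 2-methylbut-2-ene, t-BuOH/H2O, 20 °C
Reagents that add atoms: sodium chlorite [Na+].[O-]Cl=O
Why: Pinnick oxidation should convert the enal into the acrylic acid under buffered conditions that leave the methylene lactone, the ester and the alkenes intact while 2-methylbut-2-ene scavenges the hypochlorite by-product.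

**Compound list**
1 | buta-2,3-dien-1-ol | C=C=CCO | starting material
2 | 3-methylbut-3-enoic acid | C=C(C)CC(=O)O | starting material
3 | buta-2,3-dien-1-yl 3-methylbut-3-enoate | C=C(C)CC(=O)OCC=C=C | intermediate
4 | boron ketene acetal of 3 (E(O)-enolate on the (R,R)-diazaborolidine) | C=C(C)/C=C(\OCC=C=C)OB1N(S(=O)(=O)c2cc(cc(c2)C(F)(F)F)C(F)(F)F)[C@H](c2ccccc2)[C@@H](c2ccccc2)N1S(=O)(=O)c1cc(cc(c1)C(F)(F)F)C(F)(F)F | intermediate
5 | acyloxyborane of acid 6 | O=C([C@@H](C(C)=C)C(=C)C=C)OB1N(S(=O)(=O)c2cc(cc(c2)C(F)(F)F)C(F)(F)F)[C@H](c2ccccc2)[C@@H](c2ccccc2)N1S(=O)(=O)c1cc(cc(c1)C(F)(F)F)C(F)(F)F | intermediate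
6 | (2S)-3-methylidene-2-(prop-1-en-2-yl)pent-4-enoic acid | OC(=O)[C@@H](C(C)=C)C(=C)C=C | intermediate
7 | (2S)-3-methylidene-2-(prop-1-en-2-yl)pent-4-en-1-ol | OC[C@@H](C(C)=C)C(=C)C=C | intermediate
8 | (2S)-3-methylidene-2-(prop-1-en-2-yl)pent-4-enal | O=C[C@@H](C(C)=C)C(=C)C=C | intermediate
9 | methyl prop-2-ynoate | COC(=O)C#C | starting material
10 | methyl (4R,5S)-4-hydroxy-6-methylidene-5-(prop-1-en-2-yl)oct-7-en-2-ynoate | COC(=O)C#C[C@H](O)[C@@H](C(C)=C)C(=C)C=C | intermediate
11 | methyl (2Z,4S,5S)-4-hydroxy-6-methylidene-5-(prop-1-en-2-yl)octa-2,7-dienoate | COC(=O)/C=C\[C@H](O)[C@@H](C(C)=C)C(=C)C=C | intermediate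
12 | (5S)-5-[(3S)-2-methyl-4-methylidenehexa-1,5-dien-3-yl]furan-2(5H)-one | O=C1O[C@H]([C@@H](C(C)=C)C(=C)C=C)C=C1 | intermediate
13 | bis(phenylsulfanyl)methane | C(Sc1ccccc1)Sc1ccccc1 | starting material
14 | lithium enolate of the conjugate adduct of 12 and 13 | [Li+].[O-]C1=C[C@H](C(Sc2ccccc2)Sc2ccccc2)[C@@H]([C@@H](C(C)=C)C(=C)C=C)O1 | intermediate
15 | lithium alkoxide of the 3-(hydroxymethyl) lactone | O=C1O[C@H]([C@@H](C(C)=C)C(=C)C=C)[C@@H](C(Sc2ccccc2)Sc2ccccc2)[C@@H]1C[O-].[Li+] | intermediate
16 | [(3R,4S,5R)-4-[bis(phenylsulfanyl)methyl]-5-[(3S)-2-methyl-4-methylidenehexa-1,5-dien-3-yl]-2-oxooxolan-3-yl]methyl acetate | O=C1O[C@H]([C@@H](C(C)=C)C(=C)C=C)[C@@H](C(Sc2ccccc2)Sc2ccccc2)[C@@H]1COC(C)=O | intermediate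
17 | [(3R,4S,5R)-4-formyl-5-[(3S)-2-methyl-4-methylidenehexa-1,5-dien-3-yl]-2-oxooxolan-3-yl]methyl acetate | O=C1O[C@H]([C@@H](C(C)=C)C(=C)C=C)[C@@H](C=O)[C@@H]1COC(C)=O | intermediate
18 | [(3R,3aR,4R,6S,7S,7aR)-6-ethenyl-4-hydroxy-6-methyl-2-oxo-7-(prop-1-en-2-yl)octahydro-1-benzofuran-3-yl]methyl acetate | C=C[C@]1(C)C[C@@H](O)[C@H]2[C@H](COC(C)=O)C(=O)O[C@@H]2[C@H]1C(C)=C | intermediate
19 | (2E)-2-methylbut-2-enoyl chloride (tigloyl chloride) | C/C=C(\C)C(Cl)=O | starting material
20 | (3R,3aR,4R,6S,7S,7aR)-3-(acetoxymethyl)-6-ethenyl-6-methyl-2-oxo-7-(prop-1-en-2-yl)octahydro-1-benzofuran-4-yl (2E)-2-methylbut-2-enoate | C=C[C@]1(C)C[C@@H](OC(=O)/C(C)=C/C)[C@H]2[C@H](COC(C)=O)C(=O)O[C@@H]2[C@H]1C(C)=C | intermediate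
21 | (3aR,4R,6S,7S,7aR)-6-ethenyl-6-methyl-3-methylidene-2-oxo-7-(prop-1-en-2-yl)octahydro-1-benzofuran-4-yl (2E)-2-methylbut-2-enoate | C=C[C@]1(C)C[C@@H](OC(=O)/C(C)=C/C)[C@H]2C(=C)C(=O)O[C@@H]2[C@H]1C(C)=C | intermediate
22 | (3aR,4R,6S,7R,7aR)-6-ethenyl-7-(3-hydroxyprop-1-en-2-yl)-6-methyl-3-methylidene-2-oxooctahydro-1-benzofuran-4-yl (2E)-2-methylbut-2-enoate | C=C[C@]1(C)C[C@@H](OC(=O)/C(C)=C/C)[C@H]2C(=C)C(=O)O[C@@H]2[C@H]1C(=C)CO | intermediate
23 | (3aR,4R,6S,7R,7aR)-6-ethenyl-6-methyl-3-methylidene-2-oxo-7-(3-oxoprop-1-en-2-yl)octahydro-1-benzofuran-4-yl (2E)-2-methylbut-2-enoate | C=C[C@]1(C)C[C@@H](OC(=O)/C(C)=C/C)[C@H]2C(=C)C(=O)O[C@@H]2[C@H]1C(=C)C=O | intermediate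
24 | 2-[(3aR,4R,6S,7R,7aR)-6-ethenyl-6-methyl-3-methylidene-4-{[(2E)-2-methylbut-2-enoyl]oxy}-2-oxooctahydro-1-benzofuran-7-yl]prop-2-enoic acid | C=C[C@]1(C)C[C@@H](OC(=O)/C(C)=C/C)[C@H]2C(=C)C(=O)O[C@@H]2[C@H]1C(=C)C(=O)O | target

**Step count and risks**
Total step count: 12. Longest linear sequence: 12 (steps 1 to 12; compounds 9, 13 and 19 are purchased).

Steps most likely to fail:

Step 9. Methyl may transfer from aluminium to the carbonyl carbon before the ring closes, methyl may be delivered to the distal allyl terminus C2, or the ring may close by an ene reaction through the isopropenyl group. The fallback splits the event into two known operations and sets out from 17. Me2AlCl (2.2 equiv), CH2Cl2, −78 °C, should effect a chloride-terminated Prins cyclisation, the documented course of dialkylaluminium chloride-promoted aldehyde–alkene additions with syn delivery of chloride. This gives the tertiary allylic chloride that is the analogue of 18 with Cl in place of the C10 methyl, cis to the C8 hydroxyl, F1. The tertiary chloride is then exchanged for methyl with Me2TiCl2 (from Me2Zn and TiCl4), CH2Cl2, −78 to −30 °C, a known methylation of tertiary alkyl chlorides, here through the allyl cation held next to the C8 titanium alkoxide. This returns to the route at 18.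

Step 5. Configuration at C5 may be lost by enolisation of 8 during the slow zinc-mediated addition, and catalyst control at C6 may be incomplete. The fallback avoids the free aldehyde and sets out from 6. Amide formation (EDC·HCl, MeNH(OMe)·HCl, N-methylmorpholine, CH2Cl2) gives (2S)-N-methoxy-N-methyl-3-methylidene-2-(prop-1-en-2-yl)pent-4-enamide F2. Acylation of the lithium acetylide of 9 (LiHMDS, THF, −78 °C) gives methyl (5S)-6-methylidene-4-oxo-5-(prop-1-en-2-yl)oct-7-en-2-ynoate F3, which exists only after neutral work-up. CBS reduction of the ynone (the enantiomer of 2-methyl-CBS-oxazaborolidine that gives the (4R) alcohol, catecholborane, toluene, −78 °C) then sets C6 by reagent control and returns to the route at 10.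

Step 2. Enolate geometry or enolate face may be poorly controlled on the allenylmethyl ester, giving low enantiomeric purity, and the deconjugated ester may isomerise to the conjugated dienoate before it rearranges. The fallback replaces reagent control by resolution and sets out from 3. A standard Ireland–Claisen rearrangement (LDA, Me3SiCl, THF, −78 to 25 °C) proceeds through buta-2,3-dien-1-yl trimethylsilyl ketene acetal F4 and trimethylsilyl 3-methylidene-2-(prop-1-en-2-yl)pent-4-enoate F5. Dilute HCl then gives racemic 3-methylidene-2-(prop-1-en-2-yl)pent-4-enoic acid F6. Crystallisation with the appropriate 1-phenylethylamine enantiomer gives 1-phenylethylammonium (2S)-3-methylidene-2-(prop-1-en-2-yl)pent-4-enoate F7, and acidification returns to the route at 6.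

**Further compounds**
F1 | step 9 | analogue of 18 with chlorine in place of the C10 methyl group, cis to the C8 hydroxyl | C=C[C@]1(Cl)C[C@@H](O)[C@H]2[C@H](COC(C)=O)C(=O)O[C@@H]2[C@H]1C(C)=C
F2 | step 5 | (2S)-N-methoxy-N-methyl-3-methylidene-2-(prop-1-en-2-yl)pent-4-enamide | CON(C)C(=O)[C@@H](C(C)=C)C(=C)C=C
F3 | step 5 | methyl (5S)-6-methylidene-4-oxo-5-(prop-1-en-2-yl)oct-7-en-2-ynoate | COC(=O)C#CC(=O)[C@@H](C(C)=C)C(=C)C=C
F4 | step 2 | buta-2,3-dien-1-yl trimethylsilyl ketene acetal of 3 | C=C(C)C=C(OCC=C=C)O[Si](C)(C)C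
F5 | step 2 | trimethylsilyl 3-methylidene-2-(prop-1-en-2-yl)pent-4-enoate (racemic) | C=CC(=C)C(C(C)=C)C(=O)O[Si](C)(C)C
F6 | step 2 | 3-methylidene-2-(prop-1-en-2-yl)pent-4-enoic acid (racemic) | OC(=O)C(C(C)=C)C(=C)C=C
F7 | step 2 | 1-phenylethylammonium (2S)-3-methylidene-2-(prop-1-en-2-yl)pent-4-enoate (hand of the amine not drawn) | CC([NH3+])c1ccccc1.[O-]C(=O)[C@@H](C(C)=C)C(=C)C=C
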